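**Retrosynthetic overview**
- The target is reached by global O-debenzylation of a tetra-O-benzyl biflavone.
- The C3–C6″ biaryl bond comes from a Suzuki union of a 3-borylated acacetin-type flavone with 6-iodo-7,4′-di-O-benzylapigenin (supporting step).
- Key disconnection: the pyranone O1–C2 bond of the acacetin unit. A debenzylative, gold-catalysed oxyboration of an aryl ynone closes ring C through C–O bond formation and places boron on C3 in the same operation.
- The ynone comes from 1,3,5-tris(benzyloxy)benzene and 3-(4-methoxyphenyl)propiolic acid; the iodide comes from apigenin by 7,4′-dibenzylation and 5-OH-directed C6 iodination.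
- Ring order: both rings of the apigenin unit are bought intact; ring C of the acacetin unit is the only ring made (step 4), before the biaryl union.

Assumption: the SMILES has no stereocentre and no descriptor for the C3–C6″ axis, so the compound is made as drawn and no stereocontrol step is included.

Abbreviations: Bn = benzyl; BrBcat = B-bromocatecholborane; Bpin = pinacolboryl; IPr = 1,3-bis(2,6-diisopropylphenyl)imidazol-2-ylidene; SPhos = 2-dicyclohexylphosphino-2′,6′-dimethoxybiphenyl.

**Step 1**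
Reactants: 1 apigenin (5,7-dihydroxy-2-(4-hydroxyphenyl)-4H-chromen-4-one)
Product: 2 7-(benzyloxy)-2-[4-(benzyloxy)phenyl]-5-hydroxy-4H-chromen-4-one
Conditions: BnBr (2.2 equiv), K2CO3, DMF, 23 °C
Reagents that add atoms: benzyl bromide, BrCc1ccccc1
Why: Williamson ether synthesis in which the acidic 7- and 4′-phenols are alkylated while the 5-OH, locked in a hydrogen bond to the C4 carbonyl, stays free; no stereocentre is formed.

**Step 2**
Reactants: 2 7-(benzyloxy)-2-[4-(benzyloxy)phenyl]-5-hydroxy-4H-chromen-4-one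
Product: 3 7-(benzyloxy)-2-[4-(benzyloxy)phenyl]-5-hydroxy-6-iodo-4H-chromen-4-one
Conditions: BnMe3N+ ICl2− (1.1 equiv), CaCO3, CH2Cl2/MeOH 5:2, 23 °C
Reagents that add atoms: benzyltrimethylammonium dichloroiodate, C[N+](C)(C)Cc1ccccc1.Cl[I-]Cl
Why: Electrophilic aromatic iodination that goes ortho to the free chelated 5-OH of 5-hydroxy-7-alkoxyflavones, so iodine enters C6 and not C8, with the acid buffered by CaCO3; no stereocentre is formed.

**Step 3**
Reactants: 4 1,3,5-tris(benzyloxy)benzene; 5 3-(4-methoxyphenyl)prop-2-ynoic acid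
Product: 7 3-(4-methoxyphenyl)-1-[2,4,6-tris(benzyloxy)phenyl]prop-2-yn-1-one, via mixed trifluoroacetic anhydride 6 (not isolated)
Conditions: 5, (CF3CO)2O (1.5 equiv), CH2Cl2, 0 °C; then 4, 85% H3PO4 (cat.), 0 → 23 °C
Reagents that add atoms: none
Why: Friedel–Crafts acylation of the very electron-rich, threefold-symmetric triether by the mixed anhydride made in the flask, where all three ring positions are equivalent and the ketone product is deactivated against a second acylation; no stereocentre is formed.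

**Step 4**
Reactants: 7 3-(4-methoxyphenyl)-1-[2,4,6-tris(benzyloxy)phenyl]prop-2-yn-1-one
Product: 10 5,7-bis(benzyloxy)-2-(4-methoxyphenyl)-3-(4,4,5,5-tetramethyl-1,3,2-dioxaborolan-2-yl)-4H-chromen-4-one, via aryl catecholborate ynone 8 (not isolated), via 3-catecholboryl flavone 9 (not isolated)
Conditions: BrBcat (1.0 equiv), toluene, −40 → 23 °C; then (IPr)Au(O2CCF3) (5 mol %), NaO2CCF3 (20 mol %), 60 °C; then pinacol (3 equiv), 23 °C
Reagents that add atoms: B-bromocatecholborane, BrB1Oc2ccccc2O1; pinacol, CC(C)(O)C(C)(C)O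
Why: Proposed new method: debenzylative anti-oxyboration, in which BrBcat held on the ynone carbonyl cleaves one of the two equivalent ortho benzyl ethers by bromide attack at the benzylic carbon to give the chelated ArO–Bcat 8, cationic monovalent gold then π-activates the ynone so that the boron-bound aryloxy oxygen attacks the anisyl-bearing alkyne carbon 6-endo-dig (Michael polarity plus cation stabilisation by the p-anisyl group), and the C3–Au vinylgold is transmetalated to boron via CF3CO2–Bcat, which forms the pyranone O1–C2 bond and the C3–B bond together before pinacol displaces catechol; the closest known reaction types are the gold-catalysed oxyboration of 2-alkynylphenol catecholborates to 3-borylbenzofurans and the chelation-assisted ortho-dealkylation of aryl ethers by haloboranes; no stereocentre is formed.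

**Step 5**
Reactants: 10 5,7-bis(benzyloxy)-2-(4-methoxyphenyl)-3-(4,4,5,5-tetramethyl-1,3,2-dioxaborolan-2-yl)-4H-chromen-4-one; 3 7-(benzyloxy)-2-[4-(benzyloxy)phenyl]-5-hydroxy-6-iodo-4H-chromen-4-one
Product: 11 5,7-bis(benzyloxy)-3-{7-(benzyloxy)-2-[4-(benzyloxy)phenyl]-5-hydroxy-4-oxo-4H-chromen-6-yl}-2-(4-methoxyphenyl)-4H-chromen-4-one
Conditions: Pd(OAc)2 (5 mol %), SPhos (10 mol %), K3PO4 (3 equiv), toluene/H2O 10:1, 90 °C
Reagents that add atoms: none
Why: Suzuki–Miyaura cross-coupling with a bulky dialkylbiarylphosphine of the kind that delivers tetra-ortho-substituted biaryls, helped by the small free 5″-OH next to the iodide, while benzyl ethers, pyranones and the aryl methyl ether are inert; the new axis is not controlled because the target specifies none.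

**Step 6**
Reactants: 11 5,7-bis(benzyloxy)-3-{7-(benzyloxy)-2-[4-(benzyloxy)phenyl]-5-hydroxy-4-oxo-4H-chromen-6-yl}-2-(4-methoxyphenyl)-4H-chromen-4-one
Product: 12 5,7-dihydroxy-3-[5,7-dihydroxy-2-(4-hydroxyphenyl)-4-oxo-4H-chromen-6-yl]-2-(4-methoxyphenyl)-4H-chromen-4-one (target)
Conditions: H2 (1 atm), Pd/C (10 wt %), THF/MeOH 1:1, 23 °C
Reagents that add atoms: none
Why: Catalytic hydrogenolysis removes the four benzyl aryl ethers and leaves the aryl methyl ether, both carbonyls and the conjugated C2=C3 bonds of the two flavones untouched; no stereocentre is formed.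

**Compound list**
1 | apigenin, 5,7-dihydroxy-2-(4-hydroxyphenyl)-4H-chromen-4-one | O=c1cc(-c2ccc(O)cc2)oc2cc(O)cc(O)c12 | starting material
2 | 7-(benzyloxy)-2-[4-(benzyloxy)phenyl]-5-hydroxy-4H-chromen-4-one | O=c1cc(-c2ccc(OCc3ccccc3)cc2)oc2cc(OCc3ccccc3)cc(O)c12 | intermediate
3 | 7-(benzyloxy)-2-[4-(benzyloxy)phenyl]-5-hydroxy-6-iodo-4H-chromen-4-one | O=c1cc(-c2ccc(OCc3ccccc3)cc2)oc2cc(OCc3ccccc3)c(I)c(O)c12 | intermediate
4 | 1,3,5-tris(benzyloxy)benzene | c1ccc(COc2cc(OCc3ccccc3)cc(OCc3ccccc3)c2)cc1 | starting material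
5 | 3-(4-methoxyphenyl)prop-2-ynoic acid | COc1ccc(C#CC(=O)O)cc1 | starting material
6 | 3-(4-methoxyphenyl)prop-2-ynoic trifluoroacetic anhydride | COc1ccc(C#CC(=O)OC(=O)C(F)(F)F)cc1 | intermediate
7 | 3-(4-methoxyphenyl)-1-[2,4,6-tris(benzyloxy)phenyl]prop-2-yn-1-one | COc1ccc(C#CC(=O)c2c(OCc3ccccc3)cc(OCc3ccccc3)cc2OCc2ccccc2)cc1 | intermediate
8 | 1-[2-(1,3,2-benzodioxaborol-2-yloxy)-4,6-bis(benzyloxy)phenyl]-3-(4-methoxyphenyl)prop-2-yn-1-one | COc1ccc(C#CC(=O)c2c(OB3Oc4ccccc4O3)cc(OCc3ccccc3)cc2OCc2ccccc2)cc1 | intermediate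
9 | 3-(1,3,2-benzodioxaborol-2-yl)-5,7-bis(benzyloxy)-2-(4-methoxyphenyl)-4H-chromen-4-one | COc1ccc(-c2oc3cc(OCc4ccccc4)cc(OCc4ccccc4)c3c(=O)c2B2Oc3ccccc3O2)cc1 | intermediate
10 | 5,7-bis(benzyloxy)-2-(4-methoxyphenyl)-3-(4,4,5,5-tetramethyl-1,3,2-dioxaborolan-2-yl)-4H-chromen-4-one | COc1ccc(-c2oc3cc(OCc4ccccc4)cc(OCc4ccccc4)c3c(=O)c2B2OC(C)(C)C(C)(C)O2)cc1 | intermediate
11 | 5,7-bis(benzyloxy)-3-{7-(benzyloxy)-2-[4-(benzyloxy)phenyl]-5-hydroxy-4-oxo-4H-chromen-6-yl}-2-(4-methoxyphenyl)-4H-chromen-4-one | COc1ccc(-c2oc3cc(OCc4ccccc4)cc(OCc4ccccc4)c3c(=O)c2-c2c(OCc3ccccc3)cc3oc(-c4ccc(OCc5ccccc5)cc4)cc(=O)c3c2O)cc1 | intermediate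
12 | 5,7-dihydroxy-3-[5,7-dihydroxy-2-(4-hydroxyphenyl)-4-oxo-4H-chromen-6-yl]-2-(4-methoxyphenyl)-4H-chromen-4-one | COc1ccc(-c2oc3cc(O)cc(O)c3c(=O)c2-c2c(O)cc3oc(-c4ccc(O)cc4)cc(=O)c3c2O)cc1 | target

**Step count**
Total steps: 6. Longest linear sequence: 4 (steps 1, 2, 5, 6 or steps 3, 4, 5, 6).

**Three steps most likely to fail**

Step 4 (the proposed new oxyboration). Possible failures are bromide conjugate addition to the boron-activated ynone, slow gold-to-boron transfer at the electron-poor C3, or a boron-free flavone after work-up. The fallback uses known chemistry, sets out from 7 and 3, and comes back at 11. Iodine monochloride (ICl, CH2Cl2, −78 °C) effects the dealkylative iodocyclisation of 7 to 5,7-bis(benzyloxy)-3-iodo-2-(4-methoxyphenyl)-4H-chromen-4-one F1. In parallel, Miyaura borylation of 3 (B2pin2, KOAc, Pd(dppf)Cl2, dioxane, 90 °C) gives 7-(benzyloxy)-2-[4-(benzyloxy)phenyl]-5-hydroxy-6-(4,4,5,5-tetramethyl-1,3,2-dioxaborolan-2-yl)-4H-chromen-4-one F2. Suzuki coupling of F1 with F2 under the conditions of step 5 then gives 11, with the polarity of the union reversed.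

Step 5 (tetra-ortho-substituted Suzuki coupling). Possible failures are protodeboronation of 10 or no transmetalation at the hindered C3. The fallback sets out from 7 (with 3 as partner) and comes back at 11. MgBr2·OEt2 (toluene/Et2O, 23 °C) removes one ortho benzyl group by chelation to give 1-[2,4-bis(benzyloxy)-6-hydroxyphenyl]-3-(4-methoxyphenyl)prop-2-yn-1-one F3. Zerovalent palladium (Pd(PPh3)4, K2CO3, MeCN, 60 °C) with iodide 3 then carries out an arylative cyclisation: the aryl–palladium species activates the alkyne, the phenoxide attacks anti in a 6-endo mode, and reductive elimination makes the C3–C6″ bond on the linear alkyne instead of on a preformed flavone boronate, giving 11.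

Step 3 (acid-mediated alkynoylation). Possible failures are acid-induced debenzylative cyclisation of 7, hydroarylation of the ynone, or trifluoroacetylation of 4. The fallback sets out from 4 and comes back at 7. Vilsmeier–Haack formylation (POCl3, DMF, 0 → 60 °C) gives 2,4,6-tris(benzyloxy)benzaldehyde F4. 4-Ethynylanisole and n-BuLi (THF, −78 °C) give lithium (4-methoxyphenyl)acetylide F5, which adds to F4 to give racemic 3-(4-methoxyphenyl)-1-[2,4,6-tris(benzyloxy)phenyl]prop-2-yn-1-ol F6. Oxidation with MnO2 (CH2Cl2, 23 °C) gives 7 without any acid.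

**Further compounds**
F1 | step 4 | 5,7-bis(benzyloxy)-3-iodo-2-(4-methoxyphenyl)-4H-chromen-4-one | COc1ccc(-c2oc3cc(OCc4ccccc4)cc(OCc4ccccc4)c3c(=O)c2I)cc1
F2 | step 4 | 7-(benzyloxy)-2-[4-(benzyloxy)phenyl]-5-hydroxy-6-(4,4,5,5-tetramethyl-1,3,2-dioxaborolan-2-yl)-4H-chromen-4-one | O=c1cc(-c2ccc(OCc3ccccc3)cc2)oc2cc(OCc3ccccc3)c(B3OC(C)(C)C(C)(C)O3)c(O)c12
F3 | step 5 | 1-[2,4-bis(benzyloxy)-6-hydroxyphenyl]-3-(4-methoxyphenyl)prop-2-yn-1-one | COc1ccc(C#CC(=O)c2c(O)cc(OCc3ccccc3)cc2OCc2ccccc2)cc1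
F4 | step 3 | 2,4,6-tris(benzyloxy)benzaldehyde | O=Cc1c(OCc2ccccc2)cc(OCc2ccccc2)cc1OCc1ccccc1
F5 | step 3 | lithium (4-methoxyphenyl)acetylide | [Li]C#Cc1ccc(OC)cc1
F6 | step 3 | 3-(4-methoxyphenyl)-1-[2,4,6-tris(benzyloxy)phenyl]prop-2-yn-1-ol (racemic) | COc1ccc(C#CC(O)c2c(OCc3ccccc3)cc(OCc3ccccc3)cc2OCc2ccccc2)cc1
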